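**Plan**
- Retrosynthesis: after removal of the two silyl ethers, ring C is opened at C2=C3 (ester Wittig), then at C3–C4 (C-acylation of methoxymethylenetriphenylphosphorane by a ring A benzoyl chloride) and at the O1–C2 acyl bond (esterification with the ring B acid). Ring A goes back through C4–C4a (ortho-formylation) and C5–O (C–H borylation/oxidation) to 2-methoxyresorcinol, ring B through its O–prenyl bond to methyl 4-hydroxybenzoate.
- Forward order: ring A is oxygenated at C5, formylated and silylated at O7. Ring B, already carrying the prenyl ether, is then attached as the ester of the one remaining hydroxyl, the one beside the methoxy group. Aldehyde, acid and acyl ylide follow, ring C closes last, and desilylation ends the route.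
- Enabling feature: in ring C, C2 (bonded to O1 and ring B) is at the ester oxidation level and C3 (bearing OMe) is the α-carbon of the C4 ketone. C2=C3 is therefore the olefin between an aryl ester carbonyl and a keto-stabilised ylide carbon, which ring A holds ortho to each other.
- Stereochemistry: the target has no stereocentre and no stereogenic double bond (the ring C alkene is endocyclic, the prenyl alkene carries two methyl groups), so nothing has to be set.

Key step: step 11

Assumption: compounds 1, 10, 11 and 17 are taken as commercial; flavone numbering (O1, C2–C8a) is used for ring positions throughout.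

Step 1
Reactants: 1 2-methoxyresorcinol
Product: 2 2-methoxy-1,3-phenylene diacetate
Conditions: Ac2O, pyridine, 0 °C to rt
Reagents that add atoms: acetic anhydride, CC(=O)OC(C)=O
Why: O-acetylation (nucleophilic acyl substitution) masks both phenols as small esters that tolerate C–H borylation and carry no unhindered aromatic C–H of their own.

Step 2
Reactants: 2 2-methoxy-1,3-phenylene diacetate
Product: 4 5-hydroxy-2-methoxy-1,3-phenylene diacetate, via aryl pinacol boronate 3 (not isolated)
Conditions: [Ir(OMe)(cod)]2 (cat.), 4,4'-di-tert-butyl-2,2'-bipyridine (cat.), B2pin2, THF, 80 °C; volatiles removed; then Oxone (2KHSO5·KHSO4·K2SO4), acetone/H2O, rt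
Reagents that add atoms: potassium peroxymonosulfate (active salt of Oxone), [K+].[O-]S(=O)(=O)OO
Why: iridium-catalysed aromatic C–H borylation (Hartwig–Miyaura type) is sterically governed and C5 is the only ring C–H without an ortho substituent, and the boronate is then oxidised by peroxymonosulfate through a 1,2-aryl shift from boron to oxygen under conditions that spare the acetates.

Step 3
Reactants: 4 5-hydroxy-2-methoxy-1,3-phenylene diacetate
Product: 5 2-methoxy-5-(triisopropylsilyloxy)-1,3-phenylene diacetate
Conditions: iPr3SiCl, imidazole, DMF, rt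
Reagents that add atoms: triisopropylsilyl chloride, CC(C)[Si](Cl)(C(C)C)C(C)C
Why: imidazole-promoted O-silylation of the only free phenol, which is flanked by two hydrogens and so reacts readily with the bulky chlorosilane.

Step 4
Reactants: 5 2-methoxy-5-(triisopropylsilyloxy)-1,3-phenylene diacetate
Product: 6 2-methoxy-5-(triisopropylsilyloxy)benzene-1,3-diol
Conditions: K2CO3 (cat.), MeOH, 0 °C; aq. NH4Cl
Reagents that add atoms: none
Why: base-catalysed transesterification (Zemplén-type methanolysis) of aryl acetates is much faster than attack at the hindered aryl triisopropylsilyl ether, so the symmetric diol should be released with the silyl group in place.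

Step 5
Reactants: 6 2-methoxy-5-(triisopropylsilyloxy)benzene-1,3-diol
Product: 8 2,4-dihydroxy-3-methoxy-6-(triisopropylsilyloxy)benzaldehyde, via benzylic alcohol 7 (not isolated)
Conditions: MgCl2, Et3N, (CH2O)n, THF, reflux; aq. HCl
Reagents that add atoms: paraformaldehyde (formaldehyde), C=O
Why: magnesium phenoxide-directed ortho-formylation (Casnati–Skattebøl) delivers formaldehyde ortho to a phenoxide and oxidises the benzylic alkoxide by hydride transfer to a second formaldehyde, and because the two open ring positions of 6 are equivalent and the other ortho site carries the methoxy group, only one mono-aldehyde can form.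

Step 6
Reactants: 8 2,4-dihydroxy-3-methoxy-6-(triisopropylsilyloxy)benzaldehyde
Product: 9 2-hydroxy-3-methoxy-4,6-bis(triisopropylsilyloxy)benzaldehyde
Conditions: iPr3SiCl (1.1 equiv), imidazole, CH2Cl2, 0 °C to rt
Reagents that add atoms: triisopropylsilyl chloride, CC(C)[Si](Cl)(C(C)C)C(C)C
Why: regioselective O-silylation, since the hydroxyl para to the formyl group is the more acidic and is not hydrogen-bonded, whereas the ortho hydroxyl is locked in a chelate with the aldehyde and flanked on both sides.

Step 7
Reactants: 10 methyl 4-hydroxybenzoate; 11 prenyl bromide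
Product: 13 4-(3-methylbut-2-enyloxy)benzoic acid, via methyl 4-prenyloxybenzoate 12 (not isolated)
Conditions: K2CO3, DMF, 60 °C; then NaOH, H2O/MeOH, 70 °C; HCl to pH 2
Reagents that add atoms: sodium hydroxide, [Na+].[OH-]
Why: Williamson ether synthesis at the phenoxide (direct SN2 at the primary allylic bromide) followed by saponification of the methyl ester in the same pot, neither of which touches the trisubstituted alkene.

Step 8
Reactants: 9 2-hydroxy-3-methoxy-4,6-bis(triisopropylsilyloxy)benzaldehyde; 13 4-(3-methylbut-2-enyloxy)benzoic acid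
Product: 15 2-formyl-6-methoxy-3,5-bis(triisopropylsilyloxy)phenyl 4-(3-methylbut-2-enyloxy)benzoate, via 4-prenyloxybenzoyl chloride 14 (not isolated)
Conditions: 13, Me2C=C(Cl)NMe2, CH2Cl2, 0 °C to rt; then 9, Et3N, DMAP (cat.), CH2Cl2, rt
Reagents that add atoms: none
Why: the α-chloroenamine converts the acid into its chloride without releasing HCl (so the prenyl alkene is not hydrochlorinated), and DMAP-catalysed esterification then acylates the only free hydroxyl of 9, the one between the methoxy and formyl groups, which fixes the future O1 beside the 8-methoxy group.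

Step 9
Reactants: 15 2-formyl-6-methoxy-3,5-bis(triisopropylsilyloxy)phenyl 4-(3-methylbut-2-enyloxy)benzoate
Product: 16 3-methoxy-2-[4-(3-methylbut-2-enyloxy)benzoyloxy]-4,6-bis(triisopropylsilyloxy)benzoic acid
Conditions: NaClO2, NaH2PO4, 2-methylbut-2-ene (large excess), t-BuOH/THF/H2O, 0 °C to rt
Reagents that add atoms: sodium chlorite, [Na+].[O-]Cl=O
Why: Pinnick oxidation converts the aldehyde into the acid at mildly acidic pH without hydrolysing the aryl ester or the silyl ethers, and the large excess of 2-methylbut-2-ene should intercept hypochlorous acid before it reaches the prenyl double bond or ring A.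

Step 10
Reactants: 16 3-methoxy-2-[4-(3-methylbut-2-enyloxy)benzoyloxy]-4,6-bis(triisopropylsilyloxy)benzoic acid; 17 (methoxymethyl)triphenylphosphonium chloride
Product: 20 2-methoxy-1-{3-methoxy-2-[4-(3-methylbut-2-enyloxy)benzoyloxy]-4,6-bis(triisopropylsilyloxy)phenyl}-2-(triphenyl-λ5-phosphanylidene)ethan-1-one, via acid chloride 18 (not isolated), via acylphosphonium chloride 19 (not isolated)
Conditions: 16, Me2C=C(Cl)NMe2, CH2Cl2, rt; solution added at −78 °C to Ph3P=CHOMe [17 (2.1 equiv), NaN(SiMe3)2 (2.0 equiv), THF, 0 °C]; −78 to 0 °C; filtration through neutral alumina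
Reagents that add atoms: none
Why: Bestmann-type C-acylation of a non-stabilised phosphorus ylide by an acid chloride, which at −78 °C should be far faster than attack on the aryl ester, followed by transylidation in which the second ylide equivalent deprotonates the acylphosphonium salt to the keto-stabilised α-methoxy ylide.

Step 11
Reactants: 20 2-methoxy-1-{3-methoxy-2-[4-(3-methylbut-2-enyloxy)benzoyloxy]-4,6-bis(triisopropylsilyloxy)phenyl}-2-(triphenyl-λ5-phosphanylidene)ethan-1-one
Product: 21 3,8-dimethoxy-2-[4-(3-methylbut-2-enyloxy)phenyl]-5,7-bis(triisopropylsilyloxy)-4H-chromen-4-one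
Conditions: PhMe, 110 °C, argon
Reagents that add atoms: none
Why: On heating, the carbanionic carbon of the keto-stabilised α-methoxy ylide adds to the carbonyl of the neighbouring 4-prenyloxybenzoate, the betaine closes to an oxaphosphetane, and its collapse expels Ph3PO and leaves the C2=C3 double bond with ring B on C2 and the methoxy group on C3. The closest known reaction type is the intramolecular Wittig olefination of aryl esters by 2-acyloxyphenacylidene phosphoranes, which gives chromones and flavones; here the ylide carbon carries an additional methoxy group, which should raise its nucleophilicity while adding bulk. Ring C closes in a 6-exo-trig mode, the attacked C=O lying outside the six-membered ring made up of C3, C4, C4a, C8a, O1 and C2. No stereocentre arises and the new double bond is endocyclic, so there is nothing to control stereochemically. The step needs C-attack of the ylide on the ester in preference to acyl transfer to the ylide oxygen or to a second molecule, and it needs the ring oxygen to end up beside the 8-methoxy group; the first is secured by the ortho relationship of ylide and ester, the absence of α-hydrogens in the aroyl group and the irreversible loss of Ph3PO, the second by the fact that 20 holds a single ester, placed in step 8 on the hydroxyl next to the methoxy group. The neutral medium at 110 °C lies below the onset of aryl prenyl ether rearrangement and should leave both silyl ethers intact.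

Step 12
Reactants: 21 3,8-dimethoxy-2-[4-(3-methylbut-2-enyloxy)phenyl]-5,7-bis(triisopropylsilyloxy)-4H-chromen-4-one
Product: 22 5,7-dihydroxy-3,8-dimethoxy-2-[4-(3-methylbut-2-enyloxy)phenyl]-4H-chromen-4-one
Conditions: Bu4NF, AcOH, THF, 0 °C to rt
Reagents that add atoms: none
Why: fluoride-induced cleavage of both aryl silyl ethers (driven by Si–F bond formation) under acetic acid buffering frees the 5- and 7-hydroxyls without touching the prenyl ether, the methyl ethers or the chromone.

**Compound list**
1 | 2-methoxyresorcinol (2-methoxybenzene-1,3-diol) | COc1c(O)cccc1O | starting material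
2 | 2-methoxy-1,3-phenylene diacetate | COc1c(OC(C)=O)cccc1OC(C)=O | intermediate
3 | 2-methoxy-5-(4,4,5,5-tetramethyl-1,3,2-dioxaborolan-2-yl)-1,3-phenylene diacetate | COc1c(OC(C)=O)cc(B2OC(C)(C)C(C)(C)O2)cc1OC(C)=O | intermediate
4 | 5-hydroxy-2-methoxy-1,3-phenylene diacetate | COc1c(OC(C)=O)cc(O)cc1OC(C)=O | intermediate
5 | 2-methoxy-5-(triisopropylsilyloxy)-1,3-phenylene diacetate | COc1c(OC(C)=O)cc(O[Si](C(C)C)(C(C)C)C(C)C)cc1OC(C)=O | intermediate
6 | 2-methoxy-5-(triisopropylsilyloxy)benzene-1,3-diol | COc1c(O)cc(O[Si](C(C)C)(C(C)C)C(C)C)cc1O | intermediate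
7 | 4-(hydroxymethyl)-2-methoxy-5-(triisopropylsilyloxy)benzene-1,3-diol (present as its magnesium salt) | COc1c(O)cc(O[Si](C(C)C)(C(C)C)C(C)C)c(CO)c1O | intermediate
8 | 2,4-dihydroxy-3-methoxy-6-(triisopropylsilyloxy)benzaldehyde | COc1c(O)cc(O[Si](C(C)C)(C(C)C)C(C)C)c(C=O)c1O | intermediate
9 | 2-hydroxy-3-methoxy-4,6-bis(triisopropylsilyloxy)benzaldehyde | COc1c(O[Si](C(C)C)(C(C)C)C(C)C)cc(O[Si](C(C)C)(C(C)C)C(C)C)c(C=O)c1O | intermediate
10 | methyl 4-hydroxybenzoate | COC(=O)c1ccc(O)cc1 | starting material
11 | prenyl bromide (1-bromo-3-methylbut-2-ene) | CC(C)=CCBr | starting material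
12 | methyl 4-(3-methylbut-2-enyloxy)benzoate | COC(=O)c1ccc(OCC=C(C)C)cc1 | intermediate
13 | 4-(3-methylbut-2-enyloxy)benzoic acid | OC(=O)c1ccc(OCC=C(C)C)cc1 | intermediate
14 | 4-(3-methylbut-2-enyloxy)benzoyl chloride | ClC(=O)c1ccc(OCC=C(C)C)cc1 | intermediate
15 | 2-formyl-6-methoxy-3,5-bis(triisopropylsilyloxy)phenyl 4-(3-methylbut-2-enyloxy)benzoate | COc1c(O[Si](C(C)C)(C(C)C)C(C)C)cc(O[Si](C(C)C)(C(C)C)C(C)C)c(C=O)c1OC(=O)c1ccc(OCC=C(C)C)cc1 | intermediate
16 | 3-methoxy-2-[4-(3-methylbut-2-enyloxy)benzoyloxy]-4,6-bis(triisopropylsilyloxy)benzoic acid | COc1c(O[Si](C(C)C)(C(C)C)C(C)C)cc(O[Si](C(C)C)(C(C)C)C(C)C)c(C(=O)O)c1OC(=O)c1ccc(OCC=C(C)C)cc1 | intermediate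
17 | (methoxymethyl)triphenylphosphonium chloride | COC[P+](c1ccccc1)(c1ccccc1)c1ccccc1.[Cl-] | starting material
18 | 3-methoxy-2-[4-(3-methylbut-2-enyloxy)benzoyloxy]-4,6-bis(triisopropylsilyloxy)benzoyl chloride | COc1c(O[Si](C(C)C)(C(C)C)C(C)C)cc(O[Si](C(C)C)(C(C)C)C(C)C)c(C(=O)Cl)c1OC(=O)c1ccc(OCC=C(C)C)cc1 | intermediate
19 | {1-methoxy-2-[3-methoxy-2-[4-(3-methylbut-2-enyloxy)benzoyloxy]-4,6-bis(triisopropylsilyloxy)phenyl]-2-oxoethyl}triphenylphosphonium chloride (racemic at the phosphorus-bearing carbon) | COC(C(=O)c1c(O[Si](C(C)C)(C(C)C)C(C)C)cc(O[Si](C(C)C)(C(C)C)C(C)C)c(OC)c1OC(=O)c1ccc(OCC=C(C)C)cc1)[P+](c1ccccc1)(c1ccccc1)c1ccccc1.[Cl-] | intermediate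
20 | 2-methoxy-1-{3-methoxy-2-[4-(3-methylbut-2-enyloxy)benzoyloxy]-4,6-bis(triisopropylsilyloxy)phenyl}-2-(triphenyl-λ5-phosphanylidene)ethan-1-one | COC(=P(c1ccccc1)(c1ccccc1)c1ccccc1)C(=O)c1c(O[Si](C(C)C)(C(C)C)C(C)C)cc(O[Si](C(C)C)(C(C)C)C(C)C)c(OC)c1OC(=O)c1ccc(OCC=C(C)C)cc1 | intermediate
21 | 3,8-dimethoxy-2-[4-(3-methylbut-2-enyloxy)phenyl]-5,7-bis(triisopropylsilyloxy)-4H-chromen-4-one | COc1c(-c2ccc(OCC=C(C)C)cc2)oc2c(OC)c(O[Si](C(C)C)(C(C)C)C(C)C)cc(O[Si](C(C)C)(C(C)C)C(C)C)c2c1=O | intermediate
22 | 5,7-dihydroxy-3,8-dimethoxy-2-[4-(3-methylbut-2-enyloxy)phenyl]-4H-chromen-4-one (5,7-dihydroxy-3,8-dimethoxy-4'-prenyloxyflavone) | COc1c(-c2ccc(OCC=C(C)C)cc2)oc2c(OC)c(O)cc(O)c2c1=O | target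

**Total step count:** 12
**Longest linear sequence:** 11 steps (steps 1–6 and 8–12, from 1 to 22); step 7 is a one-step branch.

**Steps most likely to fail**

Step 11. The fully substituted ylide carbon may add too slowly to the electron-rich aroyl ester, so that on prolonged heating acyl transfer to the ylide oxygen or rearrangement of the prenyl ether takes over. The fallback builds the same ring by known chemistry in which the C2–C3 bond is made by acyl transfer and O1–C2 closes last. It sets out from acid 16, which is converted as in step 10 into acid chloride 18. Treatment of 18 with diazomethane and Et3N in Et2O at 0 °C should give 2-(diazoacetyl)-6-methoxy-3,5-bis(triisopropylsilyloxy)phenyl 4-(3-methylbut-2-enyloxy)benzoate F1. Rh2(OAc)4-catalysed O–H insertion in MeOH/CH2Cl2 should then give 6-methoxy-2-(methoxyacetyl)-3,5-bis(triisopropylsilyloxy)phenyl 4-(3-methylbut-2-enyloxy)benzoate F2. LiN(SiMe3)2 in THF (−78 to 0 °C) should trigger the Baker–Venkataraman rearrangement to 1-[2-hydroxy-3-methoxy-4,6-bis(triisopropylsilyloxy)phenyl]-2-methoxy-3-[4-(3-methylbut-2-enyloxy)phenyl]propane-1,3-dione F3. Cyclodehydration of F3 with NaOAc in AcOH at 80 °C comes back to the route at flavone 21.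

Step 10. The strongly basic non-stabilised ylide may be consumed by attack on the aryl ester, or the acid chloride may lose or shift its aroyl group before C-acylation at the doubly ortho-substituted carbonyl is complete. The fallback changes the acyl donor and the base that completes ylide formation, so that no chloride and no second equivalent of the basic ylide are needed. It sets out from acid 16, which with t-BuMe2SiCl and imidazole in CH2Cl2 should give tert-butyldimethylsilyl 3-methoxy-2-[4-(3-methylbut-2-enyloxy)benzoyloxy]-4,6-bis(triisopropylsilyloxy)benzoate F4. One equivalent of Ph3P=CHOMe in THF (−78 °C to rt) is then acylated at the silyl ester carbonyl, a known mode of ylide acylation for silyl esters of O-acylsalicylic acids. In the resulting acylphosphonium tert-butyldimethylsilanolate F5 the silanolate removes the acidic α-proton, and the sequence comes back to the route at ylide 20.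

Step 5. The very electron-rich ring may condense with formaldehyde beyond the hydroxymethyl stage (quinone methide capture by a second arene, or double formylation), and attack next to the bulky silyloxy group may be slow. The fallback replaces the formaldehyde and hydride-transfer manifold by a chloroiminium electrophile (Vilsmeier–Haack formylation). It sets out from diol 6, which with POCl3 and DMF in MeCN at 0 °C should give N-{[2,4-dihydroxy-3-methoxy-6-(triisopropylsilyloxy)phenyl]methylidene}-N-methylmethanaminium chloride F6. Because both open positions of 6 are equivalent, the regiochemistry is unchanged, and hydrolysis with aqueous NaOAc at rt comes back to the route at aldehyde 8.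

**Further compounds**
F1 | step 11 | 2-(diazoacetyl)-6-methoxy-3,5-bis(triisopropylsilyloxy)phenyl 4-(3-methylbut-2-enyloxy)benzoate | COc1c(O[Si](C(C)C)(C(C)C)C(C)C)cc(O[Si](C(C)C)(C(C)C)C(C)C)c(C(=O)C=[N+]=[N-])c1OC(=O)c1ccc(OCC=C(C)C)cc1
F2 | step 11 | 6-methoxy-2-(methoxyacetyl)-3,5-bis(triisopropylsilyloxy)phenyl 4-(3-methylbut-2-enyloxy)benzoate | COCC(=O)c1c(O[Si](C(C)C)(C(C)C)C(C)C)cc(O[Si](C(C)C)(C(C)C)C(C)C)c(OC)c1OC(=O)c1ccc(OCC=C(C)C)cc1
F3 | step 11 | 1-[2-hydroxy-3-methoxy-4,6-bis(triisopropylsilyloxy)phenyl]-2-methoxy-3-[4-(3-methylbut-2-enyloxy)phenyl]propane-1,3-dione (racemic, enolisable) | COC(C(=O)c1ccc(OCC=C(C)C)cc1)C(=O)c1c(O[Si](C(C)C)(C(C)C)C(C)C)cc(O[Si](C(C)C)(C(C)C)C(C)C)c(OC)c1O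
F4 | step 10 | tert-butyldimethylsilyl 3-methoxy-2-[4-(3-methylbut-2-enyloxy)benzoyloxy]-4,6-bis(triisopropylsilyloxy)benzoate | COc1c(O[Si](C(C)C)(C(C)C)C(C)C)cc(O[Si](C(C)C)(C(C)C)C(C)C)c(C(=O)O[Si](C)(C)C(C)(C)C)c1OC(=O)c1ccc(OCC=C(C)C)cc1
F5 | step 10 | {1-methoxy-2-[3-methoxy-2-[4-(3-methylbut-2-enyloxy)benzoyloxy]-4,6-bis(triisopropylsilyloxy)phenyl]-2-oxoethyl}triphenylphosphonium tert-butyldimethylsilanolate (racemic ion pair, not isolated) | COC(C(=O)c1c(O[Si](C(C)C)(C(C)C)C(C)C)cc(O[Si](C(C)C)(C(C)C)C(C)C)c(OC)c1OC(=O)c1ccc(OCC=C(C)C)cc1)[P+](c1ccccc1)(c1ccccc1)c1ccccc1.CC(C)(C)[Si](C)(C)[O-]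
F6 | step 5 | N-{[2,4-dihydroxy-3-methoxy-6-(triisopropylsilyloxy)phenyl]methylidene}-N-methylmethanaminium chloride | COc1c(O)cc(O[Si](C(C)C)(C(C)C)C(C)C)c(C=[N+](C)C)c1O.[Cl-]
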